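**Retrosynthetic overview**
- The cyclopentanone is closed last, by Dieckmann condensation between two trans butanoate side chains on a finished cyclohexene acid, then loss of the extra carboxyl group.
- C4 (ethyl, CO2H) comes from the ring ketone: Corey–Chaykovsky spiro-epoxide, then a Meinwald 1,2-ethyl shift (key step) and Pinnick oxidation.
- C5 (ethyl, styryl) comes from an extended dienolate unmasked reductively from a γ-methoxy enone: α-ethylation, then α-styrylation.
- The two ring-fusion carbons are set on a prochiral quinol ether: a new catalytic desymmetrizing Mukaiyama–Michael addition (C7a), then enolate alkylation anti to it (C3a, trans).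
- Ring order: six-membered ring first (taken from p-benzoquinone), five-membered ring last.

Assumption: the sense of induction of the new catalyst in step 3 is taken as drawn (the catalyst antipode is chosen to fit), and the two CH(Et) centres next to the C2 carbonyl (C1, C3), carried as epimer mixtures but drawn in the target configuration, are taken to settle in the all-trans target arrangement on final equilibration.

Convention: locants C1–C7a in the descriptions are those of the target hexahydroindene; β is the face of the C7a–H of the target, α the face of the C3a–H.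

**Step 1**
Reactants: 1 p-benzoquinone (cyclohexa-2,5-diene-1,4-dione)
Product: 3 4-ethyl-4-methoxycyclohexa-2,5-dien-1-one, via lithium quinol alkoxide 2 (not isolated)
Conditions: EtLi (1.0 equiv), THF, −78 °C; then MeOSO2CF3, −78 → −20 °C
Reagents that add atoms: ethyllithium [Li]CC; methyl trifluoromethanesulfonate COS(=O)(=O)C(F)(F)F
Why: Carbonyl 1,2-addition of the alkyllithium to one C=O of the quinone gives the quinol alkoxide, which is O-methylated in situ (Williamson-type trapping) to the achiral, prochiral quinol ether; no stereocentre is formed.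

**Step 2**
Reactants: 4 methyl butanoate
Product: 6 (E)-1-methoxy-1-(trimethylsilyloxy)but-1-ene, via lithium ester enolate 5 (not isolated)
Conditions: LiN(iPr)2, THF, −78 °C; Me3SiCl, −78 °C → rt; distil
Reagents that add atoms: chlorotrimethylsilane C[Si](C)(C)Cl
Why: Kinetic ester enolization gives the E(O)-enolate, which is O-silylated (silyl ketene acetal formation); the alkene geometry has no lasting consequence.

**Step 3**
Reactants: 3 4-ethyl-4-methoxycyclohexa-2,5-dien-1-one; 6 (E)-1-methoxy-1-(trimethylsilyloxy)but-1-ene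
Product: 8 methyl 2-(2-ethyl-2-methoxy-5-oxocyclohex-3-en-1-yl)butanoate (side chain α at C7a and cis to the C7–OMe; C1 drawn as in the target), via silyl dienol ether 7 (not isolated)
Conditions: 6 (1.5 equiv), B-(o-tolyl)oxazaborolidine from α,α-diphenylprolinol protonated with HN(SO2CF3)2 (20 mol %, the antipode that gives 8 as drawn), Ph3PO (25 mol %), toluene, −40 °C; then 1 M HCl, THF, 0 °C
Reagents that add atoms: none
Why: Proposed new method: the chiral oxazaborolidinium ion binds the dienone carbonyl and tells the two enantiotopic enone arms apart while the ketene silyl acetal attacks the β-carbon anti to the C7 ethyl group (syn to OMe), the silyl group passing to the enolate oxygen to turn the catalyst over, so C7a is set under catalyst control (C7 is a temporary centre, C1 is corrected later); closest known reaction type: oxazaborolidinium-catalysed Mukaiyama–Michael additions of ketene silyl acetals to simple cycloalkenones, and metal-catalysed desymmetrizing conjugate additions to 4,4-disubstituted cyclohexadienones.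

**Step 4**
Reactants: 8 methyl 2-(2-ethyl-2-methoxy-5-oxocyclohex-3-en-1-yl)butanoate; 9 tert-butyl 2-bromobutanoate (racemic)
Product: 11 tert-butyl 2-[3-ethyl-3-methoxy-2-(1-methoxy-1-oxobutan-2-yl)-6-oxocyclohex-4-en-1-yl]butanoate (the two side chains trans: C7a side chain α; C3a side chain β), via lithium enolate 10 (not isolated)
Conditions: LiN(iPr)2 (1.05 equiv), THF, −78 °C; then 9 (1.5 equiv), DMPU, −78 → −30 °C
Reagents that add atoms: none
Why: Kinetic deprotonation gives the cross-conjugated α′-enolate (the γ-carbon is quaternary), and its SN2 alkylation by the α-bromo ester (enolate alkylation) occurs anti to the neighbouring C7a side chain, setting C3a trans to C7a; C3 forms as an epimer mixture that is corrected at the end.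

**Step 5**
Reactants: 11 tert-butyl 2-[3-ethyl-3-methoxy-2-(1-methoxy-1-oxobutan-2-yl)-6-oxocyclohex-4-en-1-yl]butanoate
Product: 13 tert-butyl 2-[3,5-diethyl-2-(1-methoxy-1-oxobutan-2-yl)-6-oxocyclohex-3-en-1-yl]butanoate (side chains trans; C5 epimers), via lithium dienolate 12 (not isolated)
Conditions: Li (2.05 equiv), NH3(l)/THF, −78 °C; then EtI (3 equiv), −78 → −33 °C
Reagents that add atoms: iodoethane CCI
Why: Dissolving-metal (Birch-type) reduction of the γ-methoxy enone expels methoxide and gives the extended lithium dienolate regiospecifically, which is C-ethylated at the α-carbon (deconjugative reductive alkylation); the temporary C7 centre disappears and the new C5 centre is not stereodefining because it is deprotonated again in step 7.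

**Step 6**
Reactants: 14 phenylacetylene (ethynylbenzene)
Product: 16 (E)-(2-bromoethenyl)benzene, via alkenylzirconocene 15 (not isolated)
Conditions: Cp2Zr(H)Cl, THF, rt; then N-bromosuccinimide, 0 °C
Reagents that add atoms: N-bromosuccinimide O=C1CCC(=O)N1Br
Why: syn-Hydrozirconation of the terminal alkyne puts Zr on the terminal carbon, and bromodezirconation with retention gives the E-alkenyl bromide.

**Step 7**
Reactants: 13 tert-butyl 2-[3,5-diethyl-2-(1-methoxy-1-oxobutan-2-yl)-6-oxocyclohex-3-en-1-yl]butanoate; 16 (E)-(2-bromoethenyl)benzene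
Product: 18 tert-butyl 2-[3,5-diethyl-2-(1-methoxy-1-oxobutan-2-yl)-6-oxo-5-[(E)-2-phenylethenyl]cyclohex-3-en-1-yl]butanoate (C5: styryl α; ethyl β), via lithium dienolate 17 (not isolated)
Conditions: LiN(SiMe3)2 (1.0 equiv), THF, −78 → 0 °C; then 16 (1.3 equiv), Pd2(dba)3 (2.5 mol %), P(t-Bu)3 (10 mol %), rt → 40 °C
Reagents that add atoms: none
Why: The C5–H (α to the ketone and allylic) is the most acidic proton, so one equivalent of base regenerates the extended dienolate, and Pd-catalysed enolate α-alkenylation (Buchwald–Hartwig-type, alkene geometry retained) builds the quaternary C5 on the face anti to the C3a side chain, giving styryl α and ethyl β.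

**Step 8**
Reactants: 19 1-iodopropane
Product: 20 diphenyl(propyl)sulfonium tetrafluoroborate
Conditions: Ph2S, AgBF4, CH2Cl2, rt, dark
Reagents that add atoms: diphenyl sulfide c1ccc(cc1)Sc1ccccc1; silver tetrafluoroborate [Ag+].F[B-](F)(F)F
Why: S-Alkylation of the sulfide by the primary iodide, driven by precipitation of AgI (sulfonium salt formation).

**Step 9**
Reactants: 18 tert-butyl 2-[3,5-diethyl-2-(1-methoxy-1-oxobutan-2-yl)-6-oxo-5-[(E)-2-phenylethenyl]cyclohex-3-en-1-yl]butanoate; 20 diphenyl(propyl)sulfonium tetrafluoroborate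
Product: 22 spiro-epoxide of 18 (C4=O replaced by a spiro 3-ethyloxirane: oxirane O α; oxirane CH(Et) β; CH epimers), via sulfonium ylide 21 (not isolated)
Conditions: 20 (1.5 equiv), LiN(iPr)2 (1.5 equiv), DME, −78 °C; then 18, −78 → −20 °C
Reagents that add atoms: none
Why: Corey–Chaykovsky epoxidation: with both side chains equatorial the α-styryl group at C5 is axial, so the sulfonium ylide adds axially from the β face and ring closure leaves the oxirane oxygen α at C4; the configuration of the oxirane CH is not controlled.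

**Step 10**
Reactants: 22 spiro-epoxide of 18
Product: 23 tert-butyl 2-[2,3,5-triethyl-2-formyl-6-(1-methoxy-1-oxobutan-2-yl)-3-[(E)-2-phenylethenyl]cyclohex-4-en-1-yl]butanoate (C4: ethyl β; CHO α)
Conditions: MeAl(OC6H2-4-Br-2,6-tBu2)2 (MABR, 20 mol %), CH2Cl2, −78 → −40 °C
Reagents that add atoms: none
Why: Meinwald (semipinacol) rearrangement: the bulky aluminium Lewis acid opens the oxirane at the tertiary C4–O bond and the ethyl group shifts 1,2 from the oxirane carbon to C4 anti to the leaving oxygen (inversion at C4), giving the quaternary aldehyde with ethyl β and CHO α; this Lewis acid at low temperature favours alkyl over hydride migration.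

**Step 11**
Reactants: 23 tert-butyl 2-[2,3,5-triethyl-2-formyl-6-(1-methoxy-1-oxobutan-2-yl)-3-[(E)-2-phenylethenyl]cyclohex-4-en-1-yl]butanoate
Product: 24 6-(1-tert-butoxy-1-oxobutan-2-yl)-1,2,4-triethyl-5-(1-methoxy-1-oxobutan-2-yl)-2-[(E)-2-phenylethenyl]cyclohex-3-ene-1-carboxylic acid
Conditions: NaClO2, NaH2PO4, 2-methylbut-2-ene, t-BuOH/H2O, 0 °C → rt
Reagents that add atoms: sodium chlorite [Na+].[O-]Cl=O
Why: Pinnick oxidation turns the hindered aldehyde into the acid without touching the alkenes (scavenger present) or any stereocentre.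

**Step 12**
Reactants: 24 6-(1-tert-butoxy-1-oxobutan-2-yl)-1,2,4-triethyl-5-(1-methoxy-1-oxobutan-2-yl)-2-[(E)-2-phenylethenyl]cyclohex-3-ene-1-carboxylic acid
Product: 27 (1S,3S,3aR,4R,5S,7aR)-1,3,4,5,7-pentaethyl-2-oxo-5-[(E)-2-phenylethenyl]-2,3,3a,4,5,7a-hexahydro-1H-indene-4-carboxylic acid (target), via tert-butyl keto ester 25 (not isolated), via keto acid 26 (not isolated)
Conditions: KOtBu (3.5 equiv), THF, 0 °C → rt; AcOH; then LiCl, DMSO–H2O, 130 °C
Reagents that add atoms: none
Why: Dieckmann condensation of the tert-butyl ester enolate onto the methyl ester closes the cyclopentanone between the two pre-set trans side chains (the trans ring fusion is inherited, not created), and Krapcho-type loss of the tert-butyl ester as isobutene and CO2 under hot, weakly basic conditions lets C1 and C3 equilibrate α to the ketone to the all-trans target arrangement.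

**Compound list**
1 | p-benzoquinone | O=C1C=CC(=O)C=C1 | starting material
2 | lithium 1-ethyl-4-oxocyclohexa-2,5-dien-1-olate | CCC1([O-])C=CC(=O)C=C1.[Li+] | intermediate (not isolated)
3 | 4-ethyl-4-methoxycyclohexa-2,5-dien-1-one | CCC1(OC)C=CC(=O)C=C1 | intermediate
4 | methyl butanoate | CCCC(=O)OC | starting material
5 | lithium (Z)-1-methoxybut-1-en-1-olate | CC/C=C(\OC)[O-].[Li+] | intermediate (not isolated)
6 | (E)-1-methoxy-1-(trimethylsilyloxy)but-1-ene | CC/C=C(\OC)O[Si](C)(C)C | intermediate
7 | methyl 2-[6-ethyl-6-methoxy-3-(trimethylsilyloxy)cyclohexa-2,4-dien-1-yl]butanoate (silyl dienol ether of 8) | CC[C@@]1(OC)C=CC(O[Si](C)(C)C)=C[C@@H]1[C@H](CC)C(=O)OC | intermediate (not isolated)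
8 | methyl 2-(2-ethyl-2-methoxy-5-oxocyclohex-3-en-1-yl)butanoate (side chain cis to OMe) | CC[C@@]1(OC)C=CC(=O)C[C@@H]1[C@H](CC)C(=O)OC | intermediate
9 | tert-butyl 2-bromobutanoate (racemic; 2-bromobutanoic acid as its tert-butyl ester) | CCC(Br)C(=O)OC(C)(C)C | starting material
10 | lithium α′-enolate of 8 | CC[C@@]1(OC)C=CC([O-])=C[C@@H]1[C@H](CC)C(=O)OC.[Li+] | intermediate (not isolated)
11 | tert-butyl 2-[3-ethyl-3-methoxy-2-(1-methoxy-1-oxobutan-2-yl)-6-oxocyclohex-4-en-1-yl]butanoate (side chains trans) | CC[C@@]1(OC)C=CC(=O)[C@@H]([C@H](CC)C(=O)OC(C)(C)C)[C@@H]1[C@H](CC)C(=O)OC | intermediate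
12 | lithium extended dienolate from 11 | CCC1=CC=C([O-])[C@@H]([C@H](CC)C(=O)OC(C)(C)C)[C@@H]1[C@H](CC)C(=O)OC.[Li+] | intermediate (not isolated)
13 | tert-butyl 2-[3,5-diethyl-2-(1-methoxy-1-oxobutan-2-yl)-6-oxocyclohex-3-en-1-yl]butanoate | CCC1=C[C@H](CC)C(=O)[C@@H]([C@H](CC)C(=O)OC(C)(C)C)[C@@H]1[C@H](CC)C(=O)OC | intermediate
14 | phenylacetylene | C#Cc1ccccc1 | starting material
15 | (E)-chlorobis(cyclopentadienyl)(2-phenylethenyl)zirconium | Cl[Zr](/C=C/c1ccccc1)(C1C=CC=C1)C1C=CC=C1 | intermediate (not isolated)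
16 | (E)-(2-bromoethenyl)benzene | Br/C=C/c1ccccc1 | intermediate
17 | lithium extended dienolate of 13 | CCC1=CC(CC)=C([O-])[C@@H]([C@H](CC)C(=O)OC(C)(C)C)[C@@H]1[C@H](CC)C(=O)OC.[Li+] | intermediate (not isolated)
18 | tert-butyl 2-[3,5-diethyl-2-(1-methoxy-1-oxobutan-2-yl)-6-oxo-5-[(E)-2-phenylethenyl]cyclohex-3-en-1-yl]butanoate | CCC1=C[C@@](/C=C/c2ccccc2)(CC)C(=O)[C@@H]([C@H](CC)C(=O)OC(C)(C)C)[C@@H]1[C@H](CC)C(=O)OC | intermediate
19 | 1-iodopropane | CCCI | starting material
20 | diphenyl(propyl)sulfonium tetrafluoroborate | CCC[S+](c1ccccc1)c1ccccc1.F[B-](F)(F)F | intermediate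
21 | diphenylsulfonium propylide | CC[CH-][S+](c1ccccc1)c1ccccc1 | intermediate (not isolated)
22 | spiro-epoxide of 18 (3-ethyloxirane at C4; O α) | CCC1=C[C@@](/C=C/c2ccccc2)(CC)[C@]3(O[C@@H]3CC)[C@@H]([C@H](CC)C(=O)OC(C)(C)C)[C@@H]1[C@H](CC)C(=O)OC | intermediate
23 | tert-butyl 2-[2,3,5-triethyl-2-formyl-6-(1-methoxy-1-oxobutan-2-yl)-3-[(E)-2-phenylethenyl]cyclohex-4-en-1-yl]butanoate | CCC1=C[C@@](/C=C/c2ccccc2)(CC)[C@](CC)(C=O)[C@@H]([C@H](CC)C(=O)OC(C)(C)C)[C@@H]1[C@H](CC)C(=O)OC | intermediate
24 | 6-(1-tert-butoxy-1-oxobutan-2-yl)-1,2,4-triethyl-5-(1-methoxy-1-oxobutan-2-yl)-2-[(E)-2-phenylethenyl]cyclohex-3-ene-1-carboxylic acid | CCC1=C[C@@](/C=C/c2ccccc2)(CC)[C@](CC)(C(=O)O)[C@@H]([C@H](CC)C(=O)OC(C)(C)C)[C@@H]1[C@H](CC)C(=O)OC | intermediate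
25 | 3-(tert-butoxycarbonyl)-1,3,4,5,7-pentaethyl-2-oxo-5-[(E)-2-phenylethenyl]-2,3,3a,4,5,7a-hexahydro-1H-indene-4-carboxylic acid | CCC1=C[C@@](/C=C/c2ccccc2)(CC)[C@](CC)(C(=O)O)[C@@H]2[C@@H]1[C@H](CC)C(=O)[C@]2(CC)C(=O)OC(C)(C)C | intermediate (not isolated)
26 | 1,3,4,5,7-pentaethyl-2-oxo-5-[(E)-2-phenylethenyl]-2,3,3a,4,5,7a-hexahydro-1H-indene-3,4-dicarboxylic acid | CCC1=C[C@@](/C=C/c2ccccc2)(CC)[C@](CC)(C(=O)O)[C@@H]2[C@@H]1[C@H](CC)C(=O)[C@]2(CC)C(=O)O | intermediate (not isolated)
27 | (1S,3S,3aR,4R,5S,7aR)-1,3,4,5,7-pentaethyl-2-oxo-5-[(E)-2-phenylethenyl]-2,3,3a,4,5,7a-hexahydro-1H-indene-4-carboxylic acid | CCC1=C[C@@](/C=C/c2ccccc2)(CC)[C@](CC)(C(=O)O)[C@@H]2[C@@H]1[C@H](CC)C(=O)[C@H]2CC | target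

**Step count**
Total: 12 steps. Longest linear sequence: 9 steps (1, 3, 4, 5, 7, 9, 10, 11, 12); steps 2, 6 and 8 each prepare one reagent.

**Three steps most likely to fail**

Step 3 (the new reaction) may give low conversion at the hindered β-carbon or low enantioselectivity. The fallback is a known auxiliary-controlled titanium-enolate Michael addition. It sets out from 3. Butanoyl chloride is joined to lithiated (R)-4-benzyloxazolidin-2-one (n-BuLi, THF, −78 °C) to give (R)-4-benzyl-3-butanoyloxazolidin-2-one F1. Its chlorotitanium enolate (TiCl4, i-Pr2NEt, CH2Cl2, −78 → 0 °C) adds to 3 to give the imide adduct F2, and MeOMgBr in MeOH exchanges the auxiliary for the methyl ester. The route is rejoined at 8; the auxiliary antipode is chosen to give the ring configuration of 8.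

Step 7 may give γ- instead of α-alkenylation, or stall at the quaternary centre. The fallback is a known aldol, dehydration and Heck sequence. It sets out from 13. The lithium dienolate (LiN(SiMe3)2, THF, −78 °C) is trapped with acetaldehyde at the α-carbon, anti to the C3a side chain, to give the 5-(1-hydroxyethyl) ketone F3. Burgess reagent (benzene, 50 °C) dehydrates it towards the methyl group, the only direction open, to give the 5-vinyl ketone F4. Heck arylation with iodobenzene (Pd(OAc)2, P(o-tol)3, Et3N, MeCN, 80 °C) then gives the E-styryl compound. The route is rejoined at 18.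

Step 9 may fail because the ketone is flanked by a quaternary carbon and the basic ylide may only enolize it, which would also scramble C3a. The fallback is a known two-stage selenium-based epoxide synthesis with a non-basic nucleophile. It sets out from 18. Propanal and benzeneselenol (ZnCl2, CH2Cl2) give 1,1-bis(phenylselanyl)propane F5, and n-BuLi (THF, −78 °C) converts it into 1-lithio-1-(phenylselanyl)propane F6. This adds axially to the ketone to give the β-hydroxy selenide F7. Se-methylation with MeOSO2CF3 gives the selenonium triflate F8, and KOH (aq.)/Et2O closes the oxirane with loss of the selenide. The route is rejoined at 22.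

**Further compounds**
F1 | step 3 | (R)-4-benzyl-3-butanoyloxazolidin-2-one | CCCC(=O)N1[C@H](Cc2ccccc2)COC1=O
F2 | step 3 | (R)-4-benzyl-3-[2-(2-ethyl-2-methoxy-5-oxocyclohex-3-en-1-yl)butanoyl]oxazolidin-2-one | CC[C@@]1(OC)C=CC(=O)C[C@@H]1[C@H](CC)C(=O)N2[C@H](Cc3ccccc3)COC2=O
F3 | step 7 | tert-butyl 2-[3,5-diethyl-5-(1-hydroxyethyl)-2-(1-methoxy-1-oxobutan-2-yl)-6-oxocyclohex-3-en-1-yl]butanoate (carbinol epimers) | CCC1=C[C@@](C(C)O)(CC)C(=O)[C@@H]([C@H](CC)C(=O)OC(C)(C)C)[C@@H]1[C@H](CC)C(=O)OC
F4 | step 7 | tert-butyl 2-[5-ethenyl-3,5-diethyl-2-(1-methoxy-1-oxobutan-2-yl)-6-oxocyclohex-3-en-1-yl]butanoate | CCC1=C[C@@](C=C)(CC)C(=O)[C@@H]([C@H](CC)C(=O)OC(C)(C)C)[C@@H]1[C@H](CC)C(=O)OC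
F5 | step 9 | 1,1-bis(phenylselanyl)propane | CCC([Se]c1ccccc1)[Se]c1ccccc1
F6 | step 9 | 1-lithio-1-(phenylselanyl)propane | CCC([Li])[Se]c1ccccc1
F7 | step 9 | β-hydroxy selenide from 18 (C4–OH α; C4–CH(Et)SePh β; CH epimers) | CCC1=C[C@@](/C=C/c2ccccc2)(CC)[C@@](O)(C(CC)[Se]c2ccccc2)[C@@H]([C@H](CC)C(=O)OC(C)(C)C)[C@@H]1[C@H](CC)C(=O)OC
F8 | step 9 | Se-methyl selenonium triflate of F7 | CCC1=C[C@@](/C=C/c2ccccc2)(CC)[C@@](O)(C(CC)[Se+](C)c2ccccc2)[C@@H]([C@H](CC)C(=O)OC(C)(C)C)[C@@H]1[C@H](CC)C(=O)OC.[O-]S(=O)(=O)C(F)(F)F
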